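## Retrosynthetic overview

- Mollicellin A is taken back to its methyl ether; the last step frees the phenol ortho to the aldehyde.
- Strategic feature: in ring A the carbon bearing CHO and the carbon bearing the diaryl ether oxygen are ortho neighbours, set between the phenol carbon and the lactone carbonyl carbon. That ether oxygen lies in the seven-membered dioxepinone ring C with all four ortho positions substituted. The two carbons are therefore treated as the two ends of an aryne: the ring B phenoxide of a depside adds to one end, and DMF formylates the arylmagnesium left at the other.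
- The depside is the ester of a ring A acid (2-sulfonyloxy-3-iodo aryne precursor, from 3,5-dimethoxytoluene) with the 7-OH of 6,7-dihydroxy-2,2,5-trimethylchroman-4-one (from orcinol and 3,3-dimethylacrylic acid).
- Ring order: rings A and B are bought arenes, the pyranone ring D is closed on ring B, the ester joins the halves, and ring C is closed last.

Key step: step 11

Remark: the target has no stereocenter, so no step has to control configuration and no SMILES carries a stereo descriptor.

## Route

Step 1
Reactants: 1 3,5-dimethoxytoluene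
Product: 3 2-iodo-1,3-dimethoxy-5-methylbenzene, via aryllithium 2 (not isolated)
Conditions: n-BuLi, THF, 0 °C → rt; then I2, −78 °C → rt
Reagents that add atoms: iodine, II
Why: Directed ortho-metalation removes the proton between the two methoxy groups, the most acidic and doubly coordinated site, and iodine traps the aryllithium, so the halogen is placed without regioisomers.

Step 2
Reactants: 3 2-iodo-1,3-dimethoxy-5-methylbenzene
Product: 5 3-iodo-2,4-dimethoxy-6-methylbenzaldehyde, via chloro(methoxy)methyl arene 4 (not isolated)
Conditions: Cl2CHOMe, TiCl4, CH2Cl2, −78 → 0 °C; then H2O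
Reagents that add atoms: dichloromethyl methyl ether, COC(Cl)Cl; water, O
Why: Rieche formylation is chosen because the two free ring positions are equivalent (each ortho to one methoxy, para to the other, beside the methyl) and the small TiCl4-activated electrophile suits an arene that iodine deactivates and hinders; hydrolysis of the chloro ether gives the aldehyde.

Step 3
Reactants: 5 3-iodo-2,4-dimethoxy-6-methylbenzaldehyde
Product: 7 2-hydroxy-3-iodo-4-methoxy-6-methylbenzaldehyde, via aryloxydichloroborane 6 (not isolated)
Conditions: BCl3, CH2Cl2, −78 → 0 °C; then H2O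
Reagents that add atoms: none
Why: Chelation-controlled ether cleavage: BCl3 bridges the aldehyde oxygen and the ortho methoxy oxygen, so chloride removes only that methyl group and the para methoxy group should stay.

Step 4
Reactants: 7 2-hydroxy-3-iodo-4-methoxy-6-methylbenzaldehyde
Product: 8 2-formyl-6-iodo-5-methoxy-3-methylphenyl 4-chlorobenzenesulfonate
Conditions: 4-ClC6H4SO2Cl, Et3N, DMAP (cat.), CH2Cl2, 0 °C → rt
Reagents that add atoms: 4-chlorobenzenesulfonyl chloride, O=S(=O)(Cl)c1ccc(Cl)cc1
Why: Base-mediated O-sulfonylation of the phenol installs, next to the iodide, the arenesulfonate leaving group needed later for aryne generation.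

Step 5
Reactants: 8 2-formyl-6-iodo-5-methoxy-3-methylphenyl 4-chlorobenzenesulfonate
Product: 9 2-[(4-chlorophenyl)sulfonyloxy]-3-iodo-4-methoxy-6-methylbenzoic acid
Conditions: NaClO2, NaH2PO4, 2-methyl-2-butene, t-BuOH/THF/H2O, rt
Reagents that add atoms: sodium chlorite, [Na+].[O-]Cl=O
Why: Pinnick oxidation converts the hindered aldehyde into the acid under mildly acidic conditions that leave the sulfonate and the aryl iodide alone, the alkene scavenging hypochlorous acid.

Step 6
Reactants: 9 2-[(4-chlorophenyl)sulfonyloxy]-3-iodo-4-methoxy-6-methylbenzoic acid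
Product: 10 2-[(4-chlorophenyl)sulfonyloxy]-3-iodo-4-methoxy-6-methylbenzoyl chloride
Conditions: 1-chloro-N,N,2-trimethylprop-1-en-1-amine, CH2Cl2, 0 °C → rt; evaporated and used crude
Reagents that add atoms: 1-chloro-N,N,2-trimethylprop-1-en-1-amine, CC(C)=C(Cl)N(C)C
Why: The α-chloroenamine converts the doubly ortho-substituted acid into its chloride under neutral conditions, which keeps the sulfonate ester intact.

Step 7
Reactants: 11 orcinol (5-methylbenzene-1,3-diol)
Product: 12 2-hydroxy-6-methyl-1,4-benzoquinone
Conditions: ON(SO3K)2 (2.2 equiv), KH2PO4 buffer, H2O/acetone, 0 °C → rt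
Reagents that add atoms: potassium nitrosodisulfonate, [K+].[K+].[O]N(S(=O)(=O)[O-])S(=O)(=O)[O-]
Why: Teuber oxidation delivers oxygen to the free position para to a phenol, which in orcinol is the carbon between the second hydroxyl and the methyl group, so the 1,2,4-oxygenation pattern of ring B is set.

Step 8
Reactants: 12 2-hydroxy-6-methyl-1,4-benzoquinone
Product: 13 6-methylbenzene-1,2,4-triol
Conditions: Na2S2O4, H2O/EtOAc, rt, under argon; used at once
Reagents that add atoms: none
Why: Dithionite reduction of a quinone to its hydroquinone is fast and clean; the air-sensitive triol is carried on without storage.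

Step 9
Reactants: 13 6-methylbenzene-1,2,4-triol; 14 3,3-dimethylacrylic acid
Product: 16 6,7-dihydroxy-2,2,5-trimethylchroman-4-one, via aryl enone 15 (not isolated)
Conditions: P2O5/MeSO3H (1:10 w/w), 70 °C, under N2
Reagents that add atoms: none
Why: Friedel–Crafts acylation in P2O5/MeSO3H should go at the ring carbon beside the methyl group (ortho to one hydroxyl, para to another, as in acylations of orcinol), and the ortho hydroxyl then closes ring D onto the enone by oxa-Michael addition.

Step 10
Reactants: 10 2-[(4-chlorophenyl)sulfonyloxy]-3-iodo-4-methoxy-6-methylbenzoyl chloride; 16 6,7-dihydroxy-2,2,5-trimethylchroman-4-one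
Product: 17 6-hydroxy-2,2,5-trimethyl-4-oxochroman-7-yl 2-[(4-chlorophenyl)sulfonyloxy]-3-iodo-4-methoxy-6-methylbenzoate (the depside)
Conditions: Et3N (1.1 equiv), DMAP (cat.), CH2Cl2, −20 °C → rt
Reagents that add atoms: none
Why: Base-mediated O-acylation should select the 7-OH, which is para to the ketone-bearing carbon and so the more acidic hydroxyl, and is less hindered than the methyl-flanked 6-OH; the bulky aroyl group is expected to resist migration to the neighbouring oxygen.

Step 11
Reactants: 17 the depside; 18 N,N-dimethylformamide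
Product: 23 mollicellin A methyl ether, via arylmagnesium phenoxide 19 (not isolated), via aryne magnesium phenoxide 20 (not isolated), via cyclized arylmagnesium chloride 21 (not isolated), via magnesium hemiaminal alkoxide 22 (not isolated)
Conditions: i-PrMgCl·LiCl (2.1 equiv), THF (0.02 M), −78 °C, 30 min; −78 °C → rt; then DMF (5 equiv), −20 °C → rt; aq. NH4Cl, then 1 M HCl
Reagents that add atoms: none
Why: Proposed new method: the first equivalent of i-PrMgCl·LiCl turns the 6-OH into its magnesium phenoxide and the second exchanges the iodide to give 19, which on warming expels the neighbouring 4-chlorobenzenesulfonate to form aryne 20. The phenoxide oxygen then adds in the plane of ring A to the aryne carbon beside the ester, which makes the diaryl ether bond and closes the seven-membered ring C in an exo mode (the second aryne carbon stays outside the new ring); this leaves arylmagnesium 21, which attacks DMF to give 22, and acidic work-up releases the aldehyde. The closest known reaction type is aryne generation from a 2-magnesiated aryl sulfonate, addition of a magnesium thiolate or amide, and electrophilic trapping of the new aryl Grignard; the use of a tethered magnesium phenoxide for a seven-membered closure is the untested part. No stereocenter is formed. The step needs the oxygen on the ester-side aryne carbon and the formyl on the methoxy-side carbon: the tether can reach only the former, and the inductively withdrawing methoxy group favours carbanion development next to itself, so both effects point the same way. Chemoselectivity rests on an insertion with low steric demand, on halogen–magnesium exchange in place of amide bases (which would deprotonate the ortho-toluate methyl), and on the doubly ortho-substituted ester and the methyl-flanked, electron-rich ketone being slow toward Grignard reagents and acyl migration at these temperatures.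

Step 12
Reactants: 23 mollicellin A methyl ether
Product: 25 mollicellin A, via aryloxydichloroborane 24 (not isolated)
Conditions: BCl3, CH2Cl2, −78 → −10 °C; then H2O
Reagents that add atoms: none
Why: Chelation-controlled demethylation: BCl3 held between the formyl oxygen and the ortho methoxy oxygen cleaves only that methyl ether, while the lactone, the ketone and the chroman ether (none of which can chelate in this way) should survive at low temperature.

## Compound list

1 | 3,5-dimethoxytoluene | COc1cc(C)cc(OC)c1 | starting material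
2 | (2,6-dimethoxy-4-methylphenyl)lithium | [Li]c1c(OC)cc(C)cc1OC | intermediate
3 | 2-iodo-1,3-dimethoxy-5-methylbenzene | COc1cc(C)cc(OC)c1I | intermediate
4 | 1-[chloro(methoxy)methyl]-3-iodo-2,4-dimethoxy-6-methylbenzene | COC(Cl)c1c(C)cc(OC)c(I)c1OC | intermediate
5 | 3-iodo-2,4-dimethoxy-6-methylbenzaldehyde | Cc1cc(OC)c(I)c(OC)c1C=O | intermediate
6 | dichloro(2-formyl-6-iodo-5-methoxy-3-methylphenoxy)borane | Cc1cc(OC)c(I)c(OB(Cl)Cl)c1C=O | intermediate
7 | 2-hydroxy-3-iodo-4-methoxy-6-methylbenzaldehyde | Cc1cc(OC)c(I)c(O)c1C=O | intermediate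
8 | 2-formyl-6-iodo-5-methoxy-3-methylphenyl 4-chlorobenzenesulfonate | Cc1cc(OC)c(I)c(OS(=O)(=O)c2ccc(Cl)cc2)c1C=O | intermediate
9 | 2-[(4-chlorophenyl)sulfonyloxy]-3-iodo-4-methoxy-6-methylbenzoic acid | Cc1cc(OC)c(I)c(OS(=O)(=O)c2ccc(Cl)cc2)c1C(=O)O | intermediate
10 | 2-[(4-chlorophenyl)sulfonyloxy]-3-iodo-4-methoxy-6-methylbenzoyl chloride | Cc1cc(OC)c(I)c(OS(=O)(=O)c2ccc(Cl)cc2)c1C(=O)Cl | intermediate
11 | orcinol (5-methylbenzene-1,3-diol) | Cc1cc(O)cc(O)c1 | starting material
12 | 2-hydroxy-6-methyl-1,4-benzoquinone | CC1=CC(=O)C=C(O)C1=O | intermediate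
13 | 6-methylbenzene-1,2,4-triol | Cc1cc(O)cc(O)c1O | intermediate
14 | 3,3-dimethylacrylic acid | CC(C)=CC(=O)O | starting material
15 | 3-methyl-1-(2,4,5-trihydroxy-6-methylphenyl)but-2-en-1-one | CC(C)=CC(=O)c1c(O)cc(O)c(O)c1C | intermediate
16 | 6,7-dihydroxy-2,2,5-trimethylchroman-4-one (rings B and D) | Cc1c(O)c(O)cc2OC(C)(C)CC(=O)c12 | intermediate
17 | 6-hydroxy-2,2,5-trimethyl-4-oxochroman-7-yl 2-[(4-chlorophenyl)sulfonyloxy]-3-iodo-4-methoxy-6-methylbenzoate (depside) | Cc1cc(OC)c(I)c(OS(=O)(=O)c2ccc(Cl)cc2)c1C(=O)Oc1cc2OC(C)(C)CC(=O)c2c(C)c1O | intermediate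
18 | N,N-dimethylformamide | CN(C)C=O | starting material
19 | depside with ClMg on the 6-oxygen and on the former iodide carbon | Cc1cc(OC)c([Mg]Cl)c(OS(=O)(=O)c2ccc(Cl)cc2)c1C(=O)Oc1cc2OC(C)(C)CC(=O)c2c(C)c1O[Mg]Cl | intermediate
20 | aryne (triple bond between the former sulfonate and iodide carbons of ring A) carrying the chloromagnesium 6-phenoxide | CC1=C(C(=O)Oc2cc3OC(C)(C)CC(=O)c3c(C)c2O[Mg]Cl)C#CC(OC)=C1 | intermediate
21 | depsidone with MgCl on the ring A carbon between the methoxy carbon and the ether carbon | Cc1cc(OC)c([Mg]Cl)c2c1C(=O)Oc1cc3c(c(C)c1O2)C(=O)CC(C)(C)O3 | intermediate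
22 | chloromagnesium alkoxide of the DMF adduct (CH(OMgCl)NMe2 at the future formyl carbon) | Cc1cc(OC)c(C(O[Mg]Cl)N(C)C)c2c1C(=O)Oc1cc3c(c(C)c1O2)C(=O)CC(C)(C)O3 | intermediate
23 | mollicellin A methyl ether (full depsidone, OMe in place of the phenol OH) | Cc1cc(OC)c(C=O)c2c1C(=O)Oc1cc3c(c(C)c1O2)C(=O)CC(C)(C)O3 | intermediate
24 | dichloroboron phenoxide of mollicellin A | Cc1cc(OB(Cl)Cl)c(C=O)c2c1C(=O)Oc1cc3c(c(C)c1O2)C(=O)CC(C)(C)O3 | intermediate
25 | mollicellin A | Cc1cc(O)c(C=O)c2c1C(=O)Oc1cc3c(c(C)c1O2)C(=O)CC(C)(C)O3 | target

## Step count and risks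

Total step count: 12. Longest linear sequence: 9 steps (steps 1–6, 10, 11, 12).

Steps most likely to fail:

1. Step 11 (Proposed new method). The magnesium phenoxide may add too slowly to the aryne, so that the aryne is lost to intermolecular addition or oligomerization. The arylmagnesium formed after closure may be quenched by proton transfer from the ketone α-position, or may add to a carbonyl group, before DMF arrives. Base-induced acyl migration between the two catechol oxygens would also erode the regiochemistry of the closure.
   Fallback, setting out from 16 and coming back at 23: ring C is closed by nucleophilic aromatic substitution on a ring A fluoride that already carries the aldehyde. Bought 1-fluoro-3-methoxy-5-methylbenzene F1 is lithiated between fluorine and methoxy (n-BuLi, THF, −78 °C) and quenched with DMF to give 2-fluoro-6-methoxy-4-methylbenzaldehyde F2. This is masked as 2-(2-fluoro-6-methoxy-4-methylphenyl)-1,3-dioxolane F3 (ethylene glycol, TsOH, toluene, reflux). Lithiation at the remaining position ortho to fluorine (s-BuLi, TMEDA, THF, −78 °C) and a CO2 quench should give 3-(1,3-dioxolan-2-yl)-2-fluoro-4-methoxy-6-methylbenzoic acid F4. Aqueous HCl in THF frees 2-fluoro-3-formyl-4-methoxy-6-methylbenzoic acid F5. Its chloride, 2-fluoro-3-formyl-4-methoxy-6-methylbenzoyl chloride F6 (chloroenamine as in step 6), acylates the 7-OH of 16 under the conditions of step 10 to give 6-hydroxy-2,2,5-trimethyl-4-oxochroman-7-yl 2-fluoro-3-formyl-4-methoxy-6-methylbenzoate F7. K2CO3 in DMF at room temperature then lets the 6-phenoxide displace the fluoride, which is activated by the ortho formyl and ortho ester groups, and this gives 23.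

2. Step 10. Site selectivity between the two catechol hydroxyls may be poor, and double acylation or acyl migration under base may follow.
   Fallback, setting out from 16 and coming back at 17: the two oxygens are told apart by irreversible alkylation before the ester is made. Benzylation of the more acidic 7-OH (BnBr, K2CO3 1 equiv, DMF, rt) should give 7-(benzyloxy)-6-hydroxy-2,2,5-trimethylchroman-4-one F8. The 6-OH is capped (MOMCl, i-Pr2NEt, CH2Cl2) to give 7-(benzyloxy)-6-(methoxymethoxy)-2,2,5-trimethylchroman-4-one F9. Hydrogenolysis (H2, Pd/C, EtOAc) frees 7-hydroxy-6-(methoxymethoxy)-2,2,5-trimethylchroman-4-one F10. Acylation with 10 (Et3N, DMAP, CH2Cl2) gives 6-(methoxymethoxy)-2,2,5-trimethyl-4-oxochroman-7-yl 2-[(4-chlorophenyl)sulfonyloxy]-3-iodo-4-methoxy-6-methylbenzoate F11. Aqueous HCl in THF removes the acetal and gives 17.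

3. Step 9. C-acylation may go between the two hydroxyls instead of beside the methyl group, O-acylation and dihydrocoumarin formation may compete, and the electron-rich triol may be lost to oxidation in the hot acid.
   Fallback, setting out from 12 and coming back at 16: the ring is acylated as its stable trimethyl ether, in which the position between two methoxy groups is more hindered. Reductive methylation of 12 (Na2S2O4, then Me2SO4, K2CO3, acetone, reflux, under N2) gives 1,2,5-trimethoxy-3-methylbenzene F12. Friedel–Crafts acylation (3-methylbut-2-enoyl chloride, AlCl3, CH2Cl2, −10 °C) beside the methyl group should give 3-methyl-1-(2,4,5-trimethoxy-6-methylphenyl)but-2-en-1-one F13. BCl3 (CH2Cl2, −78 → 0 °C) cleaves the methoxy group ortho to the ketone to give 1-(2-hydroxy-4,5-dimethoxy-6-methylphenyl)-3-methylbut-2-en-1-one F14. Base (NaOAc, EtOH, reflux) closes the pyranone to 6,7-dimethoxy-2,2,5-trimethylchroman-4-one F15. BBr3 (CH2Cl2, −78 → 0 °C) removes both methyl ethers and gives 16.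

## Further compounds

F1 | step 11 | 1-fluoro-3-methoxy-5-methylbenzene | COc1cc(C)cc(F)c1
F2 | step 11 | 2-fluoro-6-methoxy-4-methylbenzaldehyde | COc1cc(C)cc(F)c1C=O
F3 | step 11 | 2-(2-fluoro-6-methoxy-4-methylphenyl)-1,3-dioxolane | COc1cc(C)cc(F)c1C1OCCO1
F4 | step 11 | 3-(1,3-dioxolan-2-yl)-2-fluoro-4-methoxy-6-methylbenzoic acid | COc1cc(C)c(C(=O)O)c(F)c1C1OCCO1
F5 | step 11 | 2-fluoro-3-formyl-4-methoxy-6-methylbenzoic acid | COc1cc(C)c(C(=O)O)c(F)c1C=O
F6 | step 11 | 2-fluoro-3-formyl-4-methoxy-6-methylbenzoyl chloride | COc1cc(C)c(C(=O)Cl)c(F)c1C=O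
F7 | step 11 | 6-hydroxy-2,2,5-trimethyl-4-oxochroman-7-yl 2-fluoro-3-formyl-4-methoxy-6-methylbenzoate | COc1cc(C)c(C(=O)Oc2cc3OC(C)(C)CC(=O)c3c(C)c2O)c(F)c1C=O
F8 | step 10 | 7-(benzyloxy)-6-hydroxy-2,2,5-trimethylchroman-4-one | Cc1c(O)c(OCc3ccccc3)cc2OC(C)(C)CC(=O)c12
F9 | step 10 | 7-(benzyloxy)-6-(methoxymethoxy)-2,2,5-trimethylchroman-4-one | Cc1c(OCOC)c(OCc3ccccc3)cc2OC(C)(C)CC(=O)c12
F10 | step 10 | 7-hydroxy-6-(methoxymethoxy)-2,2,5-trimethylchroman-4-one | Cc1c(OCOC)c(O)cc2OC(C)(C)CC(=O)c12
F11 | step 10 | 6-(methoxymethoxy)-2,2,5-trimethyl-4-oxochroman-7-yl 2-[(4-chlorophenyl)sulfonyloxy]-3-iodo-4-methoxy-6-methylbenzoate | Cc1cc(OC)c(I)c(OS(=O)(=O)c2ccc(Cl)cc2)c1C(=O)Oc1cc2OC(C)(C)CC(=O)c2c(C)c1OCOC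
F12 | step 9 | 1,2,5-trimethoxy-3-methylbenzene | Cc1cc(OC)cc(OC)c1OC
F13 | step 9 | 3-methyl-1-(2,4,5-trimethoxy-6-methylphenyl)but-2-en-1-one | CC(C)=CC(=O)c1c(C)c(OC)c(OC)cc1OC
F14 | step 9 | 1-(2-hydroxy-4,5-dimethoxy-6-methylphenyl)-3-methylbut-2-en-1-one | CC(C)=CC(=O)c1c(C)c(OC)c(OC)cc1O
F15 | step 9 | 6,7-dimethoxy-2,2,5-trimethylchroman-4-one | Cc1c(OC)c(OC)cc2OC(C)(C)CC(=O)c12
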